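**Assumption (one line):** the target is taken exactly as drawn, i.e. (2S,3S,4S,6S) on the ring and (3S,5S) on the heptenyl side chain; ligand/BINOL antipodes are quoted as expected from the usual facial-selectivity models and would be swapped for their mirror images if a calibration run shows the opposite sense.

## Retrosynthetic overview

1. Blepharocalyxin C ⇐ global desilylation ⇐ E-selective cross-metathesis of a C1′ vinyl group with a 4-silyloxystyrene.
2. The only ring is made first as a δ-lactone (16) and then converted to the tetrahydropyran by aryllithium addition and axial hydride reduction of the oxocarbenium (sets C2).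
3. Lactone 16 ⇐ acyclic α-allylated β-hydroxy ester 15 by C6–O desilylation and lactonisation.
4. 15 ⇐ new Ir-catalysed branched allylation of the chelated dianion of β-hydroxy ester 7 with allyl carbonate 14 (forms C3–C1′; the chelate sets C3, the catalyst sets C1′).
5. 7 and 14 ⇐ common aldehyde 3 (vinylogous aldol then Noyori reduction for C6 and C4; Keck allylation then cross-metathesis for C3′).

## Route

**Step 1**
Reactants: 1, methyl 3-(4-hydroxyphenyl)propanoate
Product: 2, methyl 3-[4-(triisopropylsilyloxy)phenyl]propanoate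
Conditions: TIPSCl, imidazole, DMF, 0 °C → rt
Reagents that add atoms: TIPSCl, CC(C)[Si](Cl)(C(C)C)C(C)C
Why: Standard phenol silylation; the aryl TIPS ether is chosen because it survives the later LDA, hydride, acid and Lewis-acid steps.

**Step 2**
Reactants: 2
Product: 3, 3-[4-(triisopropylsilyloxy)phenyl]propanal
Conditions: DIBAL-H (1.05 equiv), CH2Cl2, −78 °C; Rochelle salt
Reagents that add atoms: none
Why: Low-temperature DIBAL half-reduction of a methyl ester stops at the aldehyde via the stable aluminium hemiacetal.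

**Step 3**
Reactants: 3; 4, 1-methoxy-1,3-bis(trimethylsilyloxy)buta-1,3-diene (Chan's diene)
Product: 5, methyl (S)-5-hydroxy-3-oxo-7-[4-(triisopropylsilyloxy)phenyl]heptanoate
Conditions: Ti(OiPr)4 (8 mol %), (R)-BINOL (8 mol %), 4 Å MS, THF, −78 °C → rt; then TFA, −78 °C
Reagents that add atoms: none beyond 4 (COC(O[Si](C)(C)C)=CC(=C)O[Si](C)(C)C; both TMS groups are lost)
Why: Ti/BINOL-catalysed vinylogous Mukaiyama aldol; the chiral Lewis acid directs the dienolate to one aldehyde face and sets the future C6 as S.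

**Step 4**
Reactants: 5
Product: 6, methyl (S)-5-(tert-butyldimethylsilyloxy)-3-oxo-7-[4-(triisopropylsilyloxy)phenyl]heptanoate
Conditions: TBSCl, imidazole, DMF, rt
Reagents that add atoms: TBSCl, CC(C)(C)[Si](C)(C)Cl
Why: Silylation of the secondary alcohol prevents lactonisation and leaves only the β-hydroxyl free for the later chelate.

**Step 5**
Reactants: 6
Product: 7, methyl (3S,5S)-5-(tert-butyldimethylsilyloxy)-3-hydroxy-7-[4-(triisopropylsilyloxy)phenyl]heptanoate
Conditions: RuCl2[(S)-BINAP] (0.5 mol %), H2 (50 atm), MeOH, 50 °C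
Reagents that add atoms: none (H2 only)
Why: Noyori asymmetric hydrogenation of a β-keto ester is catalyst-controlled; (S)-BINAP gives the 3S carbinol (same sense as (S)-3-hydroxybutanoate), which is the future C4 and is syn to C6–O.

**Step 6**
Reactants: 3; 8, allyltributylstannane
Product: 9, (S)-1-[4-(triisopropylsilyloxy)phenyl]hex-5-en-3-ol
Conditions: (R)-BINOL (10 mol %), Ti(OiPr)4 (10 mol %), 4 Å MS, CH2Cl2, −20 °C
Reagents that add atoms: none beyond 8 (C=CC[Sn](CCCC)(CCCC)CCCC; only the allyl group is transferred)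
Why: Keck asymmetric allylation; (R)-BINOL/Ti gives the S homoallylic alcohol from linear aliphatic aldehydes and sets the future C3′.

**Step 7**
Reactants: 9
Product: 10, (S)-tert-butyl({1-[4-(triisopropylsilyloxy)phenyl]hex-5-en-3-yl}oxy)diphenylsilane
Conditions: TBDPSCl, imidazole, DMAP (cat.), DMF, rt
Reagents that add atoms: TBDPSCl, CC(C)(C)[Si](Cl)(c1ccccc1)c1ccccc1
Why: TBDPS is acid-stable, so this oxygen stays masked when the C6–OTBS group is removed in step 12.

**Step 8**
Reactants: 10; 11, methyl acrylate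
Product: 12, methyl (S,E)-5-(tert-butyldiphenylsilyloxy)-7-[4-(triisopropylsilyloxy)phenyl]hept-2-enoate
Conditions: Hoveyda–Grubbs II (3 mol %), methyl acrylate (5 equiv), CH2Cl2, 40 °C
Reagents that add atoms: none beyond 11 (C=CC(=O)OC; ethylene is lost)
Why: Olefin cross-metathesis of a type-I terminal alkene with an acrylate is selective for the cross product and gives the E-enoate (>20:1).

**Step 9**
Reactants: 12
Product: 13, (S,E)-5-(tert-butyldiphenylsilyloxy)-7-[4-(triisopropylsilyloxy)phenyl]hept-2-en-1-ol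
Conditions: DIBAL-H (2.5 equiv), CH2Cl2, −78 °C
Reagents that add atoms: none
Why: DIBAL reduces the enoate 1,2 to the E-allylic alcohol without touching the silyl ethers.

**Step 10**
Reactants: 13
Product: 14, tert-butyl (S,E)-5-(tert-butyldiphenylsilyloxy)-7-[4-(triisopropylsilyloxy)phenyl]hept-2-en-1-yl carbonate
Conditions: n-BuLi, THF, −78 °C; Boc2O, → 0 °C
Reagents that add atoms: Boc2O, CC(C)(C)OC(=O)OC(=O)OC(C)(C)C
Why: Alkoxide acylation gives a linear E-allyl tert-butyl carbonate, a standard Ir electrophile whose hindered carbonyl resists attack by the basic nucleophile of step 11.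

**Step 11 (proposed new step)**
Reactants: 7; 14
Product: 15, methyl (2S,3S,5S)-5-(tert-butyldimethylsilyloxy)-2-[(3S,5S)-5-(tert-butyldiphenylsilyloxy)-7-(4-triisopropylsilyloxyphenyl)hept-1-en-3-yl]-3-hydroxy-7-(4-triisopropylsilyloxyphenyl)heptanoate
Conditions: 7, LDA (2.2 equiv), THF, −78 → −30 °C; ZnCl2 (1.1 equiv), −78 °C; then 14 (1.1 equiv), [Ir(cod)Cl]2 (2.5 mol %), (Ra,Rc,Rc)-BINOL-derived N,N-bis(1-phenylethyl)phosphoramidite (5 mol %, pre-activated with n-PrNH2), −40 → 0 °C. The ligand antipode meant is the one that gives S branched adducts from (E)-alkyl allyl carbonates with carbon nucleophiles.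
Reagents that add atoms: none (the carbonate leaves as CO2 and t-BuO−)
Why: Proposed new method: Ir-catalysed branched-selective allylic alkylation with a Fráter–Seebach dianion as nucleophile — double deprotonation of 7 gives the O,O-chelated (Li/Zn) Z(O)-enolate, which is open only on the face anti to the C4 chain (giving the 2,3-anti, 2S,3S product) and attacks the substituted terminus of the cationic (π-allyl)Ir–phosphoramidite outer-sphere and anti to Ir, so the chelate alone fixes C3 and the ligand alone fixes C1′ (S) while the C3–C1′ bond joins the two halves; the closest known reactions are Fráter–Seebach alkylation with alkyl halides, allylation of chelated zinc ester enolates with π-allyl metal complexes, and Ir-catalysed allylation of ketone enolates and silyl ketene acetals.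

**Step 12**
Reactants: 15
Product: 16, (3S,4S,6S)-3-[(3S,5S)-5-(tert-butyldiphenylsilyloxy)-7-(4-triisopropylsilyloxyphenyl)hept-1-en-3-yl]-4-hydroxy-6-{2-[4-(triisopropylsilyloxy)phenyl]ethyl}tetrahydro-2H-pyran-2-one
Conditions: CSA (0.2 equiv), MeOH/CH2Cl2, 0 °C → rt; then concentrate, PhMe, 60 °C
Reagents that add atoms: none
Why: Mild acid cleaves only the secondary alkyl TBS ether (TBDPS and aryl silyl ethers persist) and the freed δ-hydroxy ester lactonises; no stereocentre is touched.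

**Step 13**
Reactants: 16; 17, (4-bromophenoxy)(tert-butyl)dimethylsilane
Product: 18, (3S,4S,6S)-2-[4-(tert-butyldimethylsilyloxy)phenyl]-3-[(3S,5S)-5-(tert-butyldiphenylsilyloxy)-7-(4-triisopropylsilyloxyphenyl)hept-1-en-3-yl]-6-{2-[4-(triisopropylsilyloxy)phenyl]ethyl}tetrahydro-2H-pyran-2,4-diol (lactol, anomeric mixture)
Conditions: 16, TMSCl, Et3N, CH2Cl2, 0 °C (transient 4-OTMS); 17, n-BuLi, THF, −78 °C, then the silylated lactone, −78 °C; AcOH quench; aq. citric acid/THF (TMS off)
Reagents that add atoms: none retained beyond 17 (CC(C)(C)[Si](C)(C)Oc1ccc(Br)cc1; Br is lost, TMS is transient)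
Why: Aryllithium adds once to a δ-lactone because the lithium hemiketal is stable at −78 °C (C-aryl glycoside-type addition); C2 is not yet fixed.

**Step 14**
Reactants: 18
Product: 19, (2S,3S,4S,6S)-2-[4-(tert-butyldimethylsilyloxy)phenyl]-3-[(3S,5S)-5-(tert-butyldiphenylsilyloxy)-7-(4-triisopropylsilyloxyphenyl)hept-1-en-3-yl]-6-{2-[4-(triisopropylsilyloxy)phenyl]ethyl}tetrahydro-2H-pyran-4-ol
Conditions: Et3SiH (5 equiv), BF3·OEt2 (2 equiv), CH2Cl2/MeCN, −40 → −20 °C
Reagents that add atoms: none (hydride only)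
Why: BF3 ionises the lactol to the aryl-stabilised oxocarbenium and Et3SiH delivers hydride axially (Kishi-type reduction) onto the half-chair with the C3 and C6 substituents pseudo-equatorial, so the aryl ends equatorial (2S; 2,6-cis and 2,3-trans), which is also the thermodynamic isomer.

**Step 15**
Reactants: 19; 20, 4-(tert-butyldimethylsilyloxy)styrene
Product: 21, (2S,3S,4S,6S)-2-[4-(tert-butyldimethylsilyloxy)phenyl]-3-[(3S,5S,E)-5-(tert-butyldiphenylsilyloxy)-1-(4-tert-butyldimethylsilyloxyphenyl)-7-(4-triisopropylsilyloxyphenyl)hept-1-en-3-yl]-6-{2-[4-(triisopropylsilyloxy)phenyl]ethyl}tetrahydro-2H-pyran-4-ol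
Conditions: 20 (4 equiv), Hoveyda–Grubbs II (10 mol %), CH2Cl2, 40 °C
Reagents that add atoms: none beyond 20 (C=Cc1ccc(O[Si](C)(C)C(C)(C)C)cc1; ethylene is lost)
Why: Olefin cross-metathesis between the only alkene in 19 and a styrene gives the conjugated E-styrene under thermodynamic control without affecting C1′.

**Step 16**
Reactants: 21
Product: 22, blepharocalyxin C, (2S,3S,4S,6S)-3-[(3S,5S,E)-5-hydroxy-1,7-bis(4-hydroxyphenyl)hept-1-en-3-yl]-2-(4-hydroxyphenyl)-6-[2-(4-hydroxyphenyl)ethyl]tetrahydro-2H-pyran-4-ol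
Conditions: TBAF (12 equiv), THF, 0 °C → rt, Ar; AcOH quench
Reagents that add atoms: none
Why: Fluoride cleaves all five silyl ethers (2 ArOTIPS, 2 ArOTBS, 1 sec-OTBDPS) in one operation without touching the stereocentres or the styrene.

## Compound list

1 | methyl 3-(4-hydroxyphenyl)propanoate | COC(=O)CCc1ccc(O)cc1 | starting material
2 | methyl 3-[4-(triisopropylsilyloxy)phenyl]propanoate | COC(=O)CCc1ccc(O[Si](C(C)C)(C(C)C)C(C)C)cc1 | intermediate
3 | 3-[4-(triisopropylsilyloxy)phenyl]propanal | O=CCCc1ccc(O[Si](C(C)C)(C(C)C)C(C)C)cc1 | intermediate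
4 | 1-methoxy-1,3-bis(trimethylsilyloxy)buta-1,3-diene | COC(O[Si](C)(C)C)=CC(=C)O[Si](C)(C)C | starting material
5 | methyl (S)-5-hydroxy-3-oxo-7-[4-(TIPSO)phenyl]heptanoate | COC(=O)CC(=O)C[C@@H](O)CCc1ccc(O[Si](C(C)C)(C(C)C)C(C)C)cc1 | intermediate
6 | methyl (S)-5-(TBSO)-3-oxo-7-[4-(TIPSO)phenyl]heptanoate | COC(=O)CC(=O)C[C@@H](O[Si](C)(C)C(C)(C)C)CCc1ccc(O[Si](C(C)C)(C(C)C)C(C)C)cc1 | intermediate
7 | methyl (3S,5S)-5-(TBSO)-3-hydroxy-7-[4-(TIPSO)phenyl]heptanoate | COC(=O)C[C@@H](O)C[C@@H](O[Si](C)(C)C(C)(C)C)CCc1ccc(O[Si](C(C)C)(C(C)C)C(C)C)cc1 | intermediate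
8 | allyltributylstannane | C=CC[Sn](CCCC)(CCCC)CCCC | starting material
9 | (S)-1-[4-(TIPSO)phenyl]hex-5-en-3-ol | C=CC[C@@H](O)CCc1ccc(O[Si](C(C)C)(C(C)C)C(C)C)cc1 | intermediate
10 | TBDPS ether of 9 | C=CC[C@@H](O[Si](c1ccccc1)(c1ccccc1)C(C)(C)C)CCc1ccc(O[Si](C(C)C)(C(C)C)C(C)C)cc1 | intermediate
11 | methyl acrylate | C=CC(=O)OC | starting material
12 | methyl (S,E)-5-(TBDPSO)-7-[4-(TIPSO)phenyl]hept-2-enoate | COC(=O)/C=C/C[C@@H](O[Si](c1ccccc1)(c1ccccc1)C(C)(C)C)CCc1ccc(O[Si](C(C)C)(C(C)C)C(C)C)cc1 | intermediate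
13 | (S,E)-5-(TBDPSO)-7-[4-(TIPSO)phenyl]hept-2-en-1-ol | OC/C=C/C[C@@H](O[Si](c1ccccc1)(c1ccccc1)C(C)(C)C)CCc1ccc(O[Si](C(C)C)(C(C)C)C(C)C)cc1 | intermediate
14 | tert-butyl carbonate of 13 | CC(C)(C)OC(=O)OC/C=C/C[C@@H](O[Si](c1ccccc1)(c1ccccc1)C(C)(C)C)CCc1ccc(O[Si](C(C)C)(C(C)C)C(C)C)cc1 | intermediate
15 | methyl (2S,3S,5S)-2-[(3S,5S)-hept-1-en-3-yl]-3-hydroxy ester (full name in step 11) | C=C[C@H](C[C@@H](O[Si](c1ccccc1)(c1ccccc1)C(C)(C)C)CCc1ccc(O[Si](C(C)C)(C(C)C)C(C)C)cc1)[C@H](C(=O)OC)[C@@H](O)C[C@@H](O[Si](C)(C)C(C)(C)C)CCc1ccc(O[Si](C(C)C)(C(C)C)C(C)C)cc1 | intermediate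
16 | (3S,4S,6S)-δ-lactone (full name in step 12) | C=C[C@H](C[C@@H](O[Si](c1ccccc1)(c1ccccc1)C(C)(C)C)CCc1ccc(O[Si](C(C)C)(C(C)C)C(C)C)cc1)[C@@H]1C(=O)O[C@@H](CCc2ccc(O[Si](C(C)C)(C(C)C)C(C)C)cc2)C[C@@H]1O | intermediate
17 | (4-bromophenoxy)(tert-butyl)dimethylsilane | CC(C)(C)[Si](C)(C)Oc1ccc(Br)cc1 | starting material
18 | (3S,4S,6S)-2-aryl lactol, anomeric mixture (full name in step 13) | C=C[C@H](C[C@@H](O[Si](c1ccccc1)(c1ccccc1)C(C)(C)C)CCc1ccc(O[Si](C(C)C)(C(C)C)C(C)C)cc1)[C@@H]1C(O)(c2ccc(O[Si](C)(C)C(C)(C)C)cc2)O[C@@H](CCc2ccc(O[Si](C(C)C)(C(C)C)C(C)C)cc2)C[C@@H]1O | intermediate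
19 | (2S,3S,4S,6S)-tetrahydropyran-4-ol with C1′ vinyl (full name in step 14) | C=C[C@H](C[C@@H](O[Si](c1ccccc1)(c1ccccc1)C(C)(C)C)CCc1ccc(O[Si](C(C)C)(C(C)C)C(C)C)cc1)[C@@H]1[C@@H](c2ccc(O[Si](C)(C)C(C)(C)C)cc2)O[C@@H](CCc2ccc(O[Si](C(C)C)(C(C)C)C(C)C)cc2)C[C@@H]1O | intermediate
20 | 4-(tert-butyldimethylsilyloxy)styrene | C=Cc1ccc(O[Si](C)(C)C(C)(C)C)cc1 | starting material
21 | penta-silylated blepharocalyxin C (full name in step 15) | CC(C)(C)[Si](C)(C)Oc1ccc(/C=C/[C@H](C[C@@H](O[Si](c2ccccc2)(c2ccccc2)C(C)(C)C)CCc2ccc(O[Si](C(C)C)(C(C)C)C(C)C)cc2)[C@@H]2[C@@H](c3ccc(O[Si](C)(C)C(C)(C)C)cc3)O[C@@H](CCc3ccc(O[Si](C(C)C)(C(C)C)C(C)C)cc3)C[C@@H]2O)cc1 | intermediate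
22 | blepharocalyxin C | Oc1ccc(/C=C/[C@H](C[C@@H](O)CCc2ccc(O)cc2)[C@@H]2[C@@H](c3ccc(O)cc3)O[C@@H](CCc3ccc(O)cc3)C[C@@H]2O)cc1 | target

## Summary

Total step count: 16.
Longest linear sequence: 13 steps (1 → 2 → 3 → 9 → 10 → 12 → 13 → 14 → 15 → 16 → 18 → 19 → 21 → 22).

Three steps most likely to fail:

1. **Step 11 (proposed new Ir/chelated-dianion allylation).** Risks are O-allylation or carbonate attack by the alkoxide, slow ionisation below 0 °C, and 1,3-silyl migration. Fallback with known chemistry: a dianionic Ireland–Claisen rearrangement. Convert 7 to its ester with allylic alcohol 13 (LiOH, then EDC/DMAP), treat with LDA (2.2 equiv)/TMSCl, THF, −78 °C → rt, then TMSCHN2 to give the same 15. The β-alkoxide chelate sets C3 (anti), and the chair transition state of the (E)-allyl ester with the chelated Z(O)-ketene acetal sets the same 1′S configuration, with no catalyst needed.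

2. **Step 15 (cross-metathesis at a hindered, α-branched vinyl group).** Fallback: make the aryl–vinyl bond by a Mizoroki–Heck arylation of 19 with (4-iodophenoxy)(tert-butyl)dimethylsilane (Pd(OAc)2, Ag2CO3 or Jeffery conditions), which gives the E-styrene directly.

3. **Step 13 (aryllithium addition to the α-branched β-oxy lactone).** Risks are enolisation with C3 epimerisation and retro-aldol of the ring-opened keto-alkoxide. Fallback: skip the lactone. Convert ester 15 (4-OH as its TES ether) to the Weinreb amide, add the aryllithium to give the aryl ketone, then close the ring by BiBr3/Et3SiH reductive etherification of the δ-silyloxy ketone, which gives the same 2,6-cis tetrahydropyran 19.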